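**Strategy.** The coumarin is disconnected last, at O1–C2 and C3=C4 of the pyranone ring (O1, C2, C3, C4, C4a, C8a). Because C4a sits between the two oxygen-bearing carbons C5 and C8a, with the ether at C7 para to it, the arene is a mirror-symmetric 2,6-dihydroxy-4-alkoxybenzaldehyde. Whichever phenol is acylated by Ph3P=C=C=O, intramolecular Wittig closure gives the same 5-hydroxy-7-alkoxycoumarin. The precursor carries the complete side chain, with the 9′,10′-diol held as the acetonide inherited from 2-deoxy-D-ribose. It is assembled by carboalumination–iodination, B-alkyl Suzuki coupling and a 4-O-selective Mitsunobu etherification.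

Key step: step 12

Remark on the chemistry: the target is read as (2′E,6′E,9′S,10′S) with an erythro 9′,10′-diol. This is the configuration of C3/C4 of 2-deoxy-D-ribose (sugar C1 becomes C7′, C5 becomes C11′), so no stereocentre has to be created or inverted. The tertiary C11′–OH is left free throughout, because it is inert to Mitsunobu activation and far less acidic than the phenols.

**Step 1**
Reactants: 1 2-deoxy-D-ribose
Product: 2 3,4-O-isopropylidene-2-deoxy-D-erythro-pentopyranose (lactol; anomer mixture)
Conditions: 2-methoxypropene (1.2 equiv), PPTS (cat.), EtOAc, 0 °C → rt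
Reagents that add atoms: 2-methoxypropene, COC(C)=C
Why: Acid-catalysed transketalisation should tie up the cis-3,4-diol of the pyranose form as a dioxolane (acetonide formation) without touching either stereocentre.

**Step 2**
Reactants: 2 lactol acetonide
Product: 3 [(4R,5S)-2,2-dimethyl-5-(prop-2-yn-1-yl)-1,3-dioxolan-4-yl]methanol
Conditions: dimethyl (1-diazo-2-oxopropyl)phosphonate (1.5 equiv), K2CO3, MeOH, 0 °C → rt
Reagents that add atoms: dimethyl (1-diazo-2-oxopropyl)phosphonate, CC(=O)C(=[N+]=[N-])P(=O)(OC)OC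
Why: The lactol reacts through its open hydroxy-aldehyde form in a Seyferth–Gilbert homologation (Ohira–Bestmann variant); the stereocentres are β and γ to the carbonyl and should not epimerise under the mild base.

**Step 3**
Reactants: 3 alkynol
Product: 5 (4S,5S)-2,2-dimethyl-5-(prop-2-yn-1-yl)-1,3-dioxolane-4-carboxylic acid, via dioxolane-4-carbaldehyde 4 (not isolated)
Conditions: TEMPO (0.2 equiv), PhI(OAc)2 (2.2 equiv), MeCN/H2O (1:1), rt
Reagents that add atoms: water, O
Why: Oxoammonium (TEMPO) oxidation takes the primary alcohol through the aldehyde hydrate to the acid under near-neutral conditions that should spare the alkyne, the acetonide and the α-alkoxy stereocentre.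

**Step 4**
Reactants: 5 carboxylic acid
Product: 6 methyl (4S,5S)-2,2-dimethyl-5-(prop-2-yn-1-yl)-1,3-dioxolane-4-carboxylate
Conditions: TMSCHN2, toluene/MeOH (4:1), 0 °C
Reagents that add atoms: trimethylsilyldiazomethane, C[Si](C)(C)C=[N+]=[N-]
Why: Diazoalkane O-methylation of the acid is base-free, so the cis-dioxolane centre α to the ester should not epimerise.

**Step 5**
Reactants: 6 methyl ester
Product: 8 2-[(4S,5S)-2,2-dimethyl-5-(prop-2-yn-1-yl)-1,3-dioxolan-4-yl]propan-2-ol, via methyl ketone 7 (not isolated)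
Conditions: MeMgBr (4 equiv), THF, −78 → 0 °C; aq. NH4Cl
Reagents that add atoms: methylmagnesium bromide, C[Mg]Br
Why: Double Grignard addition to the ester via the ketone should outrun enolisation at low temperature, so C10′ keeps its configuration; the excess reagent covers the acidic alkyne C–H.

**Step 6**
Reactants: 8 alkynyl tertiary alcohol
Product: 10 2-[(4S,5S)-5-[(2E)-3-iodo-2-methylprop-2-en-1-yl]-2,2-dimethyl-1,3-dioxolan-4-yl]propan-2-ol, via alkenylalane 9 (not isolated)
Conditions: AlMe3 (4 equiv), Cp2ZrCl2 (0.25 equiv), H2O (1 equiv), CH2Cl2, −20 °C; then I2, THF, −20 → 0 °C; potassium sodium tartrate work-up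
Reagents that add atoms: trimethylaluminium, C[Al](C)C; iodine, II
Why: Zirconium-catalysed Negishi carboalumination adds Me–Al syn across the terminal alkyne with methyl on the internal carbon, and iodinolysis with retention should give the E iodide; the water-accelerated low-temperature variant limits Lewis-acid exposure of the acetonide.

**Step 7**
Reactants: 11 (E)-3-methylpent-2-en-4-yn-1-ol
Product: 12 tert-butyl{[(2E)-3-methylpent-2-en-4-yn-1-yl]oxy}diphenylsilane
Conditions: TBDPSCl, imidazole, CH2Cl2, 0 °C → rt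
Reagents that add atoms: tert-butyl(chloro)diphenylsilane, CC(C)(C)[Si](Cl)(c1ccccc1)c1ccccc1
Why: Standard silylation of the primary allylic alcohol gives a non-volatile ether that tolerates hydrogenation, borane and aqueous base.

**Step 8**
Reactants: 12 silyl enyne
Product: 13 tert-butyl{[(2E)-3-methylpenta-2,4-dien-1-yl]oxy}diphenylsilane
Conditions: H2 (1 atm), Pd/CaCO3 poisoned with Pb(OAc)2, quinoline, hexane/EtOAc, rt, stopped after 1 equiv H2
Reagents that add atoms: none
Why: Lindlar-type semi-hydrogenation should stop at the vinyl group because the alkyne binds the poisoned palladium surface more strongly than the diene; the E trisubstituted olefin is not touched.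

**Step 9**
Reactants: 13 silyl diene (1.5 equiv); 10 vinyl iodide
Product: 15 2-[(4S,5S)-5-[(2E,6E)-8-{[tert-butyl(diphenyl)silyl]oxy}-2,6-dimethylocta-2,6-dien-1-yl]-2,2-dimethyl-1,3-dioxolan-4-yl]propan-2-ol, via B-alkyl-9-BBN 14 (not isolated)
Conditions: 13, 9-BBN, THF, 0 °C → rt; then 10, PdCl2(dppf) (5 mol%), AsPh3, Cs2CO3, DMF/THF/H2O, rt
Reagents that add atoms: none
Why: 9-BBN should hydroborate only the monosubstituted terminus of the diene (boron on the terminal carbon, trisubstituted alkene inert), and B-alkyl Suzuki–Miyaura coupling joins C5′ to C6′ with retention of the iodide geometry.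

**Step 10**
Reactants: 15 silyl ether
Product: 16 (2E,6E)-8-[(4S,5S)-5-(2-hydroxypropan-2-yl)-2,2-dimethyl-1,3-dioxolan-4-yl]-3,7-dimethylocta-2,6-dien-1-ol
Conditions: TBAF, THF, 0 °C → rt
Reagents that add atoms: none
Why: Fluoride-mediated desilylation should free the primary allylic alcohol without affecting the acetonide, the olefins or the tertiary alcohol.

**Step 11**
Reactants: 16 allylic alcohol; 17 2,4,6-trihydroxybenzaldehyde (3 equiv)
Product: 18 2,6-dihydroxy-4-({(2E,6E)-8-[(4S,5S)-5-(2-hydroxypropan-2-yl)-2,2-dimethyl-1,3-dioxolan-4-yl]-3,7-dimethylocta-2,6-dien-1-yl}oxy)benzaldehyde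
Conditions: PPh3, DIAD, THF, 0 °C → rt
Reagents that add atoms: 2,4,6-trihydroxybenzaldehyde 17, O=Cc1c(O)cc(O)cc1O
Why: In this Mitsunobu etherification only the primary allylic alcohol is activated (tertiary OH inert), and the 4-OH, the most acidic phenol and the only one not hydrogen-bonded to the formyl group, should be the nucleophile; excess phenol suppresses dialkylation.

**Step 12**
Reactants: 18 symmetric dihydroxybenzaldehyde; 19 (triphenylphosphoranylidene)ketene
Product: 21 5-hydroxy-7-({(2E,6E)-8-[(4S,5S)-5-(2-hydroxypropan-2-yl)-2,2-dimethyl-1,3-dioxolan-4-yl]-3,7-dimethylocta-2,6-dien-1-yl}oxy)-2H-chromen-2-one, via aryl phosphoranylideneacetate 20 (not isolated)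
Conditions: 19 (1.0 equiv, added slowly), THF, rt; then 65 °C
Reagents that add atoms: (triphenylphosphoranylidene)ketene 19, O=C=C=P(c1ccccc1)(c1ccccc1)c1ccccc1
Why: The acidic phenolic O–H protonates the ylide carbon of 19 and the phenoxide adds to the ketene carbon, giving the aryl (triphenylphosphoranylidene)acetate 20 at room temperature, where the tertiary alcohol does not react. On warming, this stabilised ylide attacks the ortho formyl group, which the remaining phenol activates by hydrogen bonding, and the oxaphosphetane collapses with loss of Ph3PO; this is the phenol acylation–intramolecular Wittig sequence known for salicylaldehydes and ketenylidene phosphoranes. The pyranone ring closes as a six-membered ring by olefination within the tether (O1–C2 first, C3=C4 second), so the ring double bond is cis by necessity. No stereocentre is formed, and C9′ and C10′ are remote and untouched. Site selectivity is not required because the two phenols are exchanged by the mirror plane through C1 and C4 of the arene, so either closure leaves the other oxygen as the 5-OH and the ether at C7. The step needs only chemoselectivity (phenol over tertiary alcohol, mono- over bis-acylation), secured by the acidity gap, by one equivalent of 19 added slowly, and by consuming it before heating.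

**Step 13**
Reactants: 21 coumarin acetonide
Product: 22 5-hydroxy-7-{[(2E,6E,9S,10S)-9,10,11-trihydroxy-3,7,11-trimethyldodeca-2,6-dien-1-yl]oxy}-2H-chromen-2-one (target)
Conditions: AcOH/H2O (4:1), 45 °C
Reagents that add atoms: none
Why: Mild aqueous acid hydrolysis of the dioxolane should release the 9′,10′-diol, while the allylic aryl ether, the trisubstituted olefins and the lactone tolerate dilute acetic acid.

**Compound list**
1 | 2-deoxy-D-ribose | O=CC[C@H](O)[C@H](O)CO | starting material
2 | 3,4-O-isopropylidene-2-deoxy-D-erythro-pentopyranose (anomer mixture) | OC1C[C@H](O2)[C@H](OC2(C)C)CO1 | intermediate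
3 | [(4R,5S)-2,2-dimethyl-5-(prop-2-yn-1-yl)-1,3-dioxolan-4-yl]methanol | C#CC[C@H](O1)[C@H](OC1(C)C)CO | intermediate
4 | (4S,5S)-2,2-dimethyl-5-(prop-2-yn-1-yl)-1,3-dioxolane-4-carbaldehyde | C#CC[C@H](O1)[C@H](OC1(C)C)C=O | intermediate
5 | (4S,5S)-2,2-dimethyl-5-(prop-2-yn-1-yl)-1,3-dioxolane-4-carboxylic acid | C#CC[C@H](O1)[C@H](OC1(C)C)C(=O)O | intermediate
6 | methyl (4S,5S)-2,2-dimethyl-5-(prop-2-yn-1-yl)-1,3-dioxolane-4-carboxylate | C#CC[C@H](O1)[C@H](OC1(C)C)C(=O)OC | intermediate
7 | 1-[(4S,5S)-2,2-dimethyl-5-(prop-2-yn-1-yl)-1,3-dioxolan-4-yl]ethan-1-one | C#CC[C@H](O1)[C@H](OC1(C)C)C(C)=O | intermediate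
8 | 2-[(4S,5S)-2,2-dimethyl-5-(prop-2-yn-1-yl)-1,3-dioxolan-4-yl]propan-2-ol | C#CC[C@H](O1)[C@H](OC1(C)C)C(C)(C)O | intermediate
9 | (E)-alkenyl(dimethyl)alane from 8, as its dimethylaluminium alkoxide | C[Al](C)/C=C(\C)C[C@H](O1)[C@H](OC1(C)C)C(C)(C)O[Al](C)C | intermediate
10 | 2-[(4S,5S)-5-[(2E)-3-iodo-2-methylprop-2-en-1-yl]-2,2-dimethyl-1,3-dioxolan-4-yl]propan-2-ol | I/C=C(\C)C[C@H](O1)[C@H](OC1(C)C)C(C)(C)O | intermediate
11 | (E)-3-methylpent-2-en-4-yn-1-ol | C#C/C(C)=C/CO | starting material
12 | tert-butyl{[(2E)-3-methylpent-2-en-4-yn-1-yl]oxy}diphenylsilane | C#C/C(C)=C/CO[Si](c1ccccc1)(c1ccccc1)C(C)(C)C | intermediate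
13 | tert-butyl{[(2E)-3-methylpenta-2,4-dien-1-yl]oxy}diphenylsilane | C=C/C(C)=C/CO[Si](c1ccccc1)(c1ccccc1)C(C)(C)C | intermediate
14 | 9-[(3E)-5-{[tert-butyl(diphenyl)silyl]oxy}-3-methylpent-3-en-1-yl]-9-borabicyclo[3.3.1]nonane | CC(C)(C)[Si](c1ccccc1)(c1ccccc1)OC/C=C(\C)CCB1C2CCCC1CCC2 | intermediate
15 | 2-[(4S,5S)-5-[(2E,6E)-8-{[tert-butyl(diphenyl)silyl]oxy}-2,6-dimethylocta-2,6-dien-1-yl]-2,2-dimethyl-1,3-dioxolan-4-yl]propan-2-ol | CC(C)(C)[Si](c1ccccc1)(c1ccccc1)OC/C=C(\C)CC/C=C(\C)C[C@H](O1)[C@H](OC1(C)C)C(C)(C)O | intermediate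
16 | (2E,6E)-8-[(4S,5S)-5-(2-hydroxypropan-2-yl)-2,2-dimethyl-1,3-dioxolan-4-yl]-3,7-dimethylocta-2,6-dien-1-ol | OC/C=C(\C)CC/C=C(\C)C[C@H](O1)[C@H](OC1(C)C)C(C)(C)O | intermediate
17 | 2,4,6-trihydroxybenzaldehyde | O=Cc1c(O)cc(O)cc1O | starting material
18 | 2,6-dihydroxy-4-(side-chain-oxy)benzaldehyde, 9′,10′-acetonide | C/C(=C\COc1cc(O)c(C=O)c(O)c1)CC/C=C(\C)C[C@H](O1)[C@H](OC1(C)C)C(C)(C)O | intermediate
19 | (triphenylphosphoranylidene)ketene | O=C=C=P(c1ccccc1)(c1ccccc1)c1ccccc1 | starting material
20 | 2-formyl-3-hydroxy-5-(side-chain-oxy)phenyl (triphenyl-λ5-phosphanylidene)acetate, 9′,10′-acetonide | C/C(=C\COc1cc(O)c(C=O)c(OC(=O)C=P(c2ccccc2)(c2ccccc2)c2ccccc2)c1)CC/C=C(\C)C[C@H](O1)[C@H](OC1(C)C)C(C)(C)O | intermediate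
21 | 5-hydroxy-7-(side-chain-oxy)-2H-chromen-2-one, 9′,10′-acetonide | C/C(=C\COc1cc(O)c2ccc(=O)oc2c1)CC/C=C(\C)C[C@H](O1)[C@H](OC1(C)C)C(C)(C)O | intermediate
22 | 5-hydroxy-7-{[(2E,6E,9S,10S)-9,10,11-trihydroxy-3,7,11-trimethyldodeca-2,6-dien-1-yl]oxy}-2H-chromen-2-one | C/C(=C\COc1cc(O)c2ccc(=O)oc2c1)CC/C=C(\C)C[C@H](O)[C@H](O)C(C)(C)O | target

**Step count.** Total: 13 steps. Longest linear sequence: 11 steps (steps 1–6 and 9–13, from 2-deoxy-D-ribose); steps 7–8 form the short branch.

**Steps most likely to fail**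

Step 12. The single equivalent of ylide may be shared unevenly between the two phenols of 18 and the phenol of the product, giving over-acylation and unreacted aldehyde. Alternatively, the electron-rich, hydrogen-bonded aldehyde may olefinate slowly, so that the sequence stalls at the acyl ylide. Fallback, from 18 back to 21: intermolecular Wittig olefination of 18 with methyl (triphenylphosphoranylidene)acetate (toluene, 80 °C) should give the methyl (E)-2,6-dihydroxycinnamate F1. Irradiation (365 nm, or visible light with a triplet sensitiser, MeCN, rt) then isomerises the E olefin to Z, and the Z ester lactonises onto either of the two equivalent phenols with loss of methanol, delivering 21. The same two bonds are formed and the symmetry argument is unchanged.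

Step 9. Hydroboration of the conjugated diene may lose chemoselectivity (attack at the internal olefin, double hydroboration), or transmetalation of the alkylborane may be slow, leading to protodeboronation and reduction of the iodide. Fallback, from 13 back to 15: hydroboration of 13 with 9-BBN followed by NaOH/H2O2 gives the homoallylic alcohol F2, which can be purified. I2, PPh3 and imidazole convert it into the primary iodide F3, and zinc dust with LiCl in THF gives the alkylzinc iodide F4. Negishi coupling of F4 with vinyl iodide 10 under Pd(PPh3)4 (THF, rt to 50 °C) should give 15, with excess zinc reagent compensating for the free tertiary hydroxyl.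

Step 11. Discrimination among the three phenols may be incomplete, with dialkylation or SN2′ attack on the activated allylic alcohol. Fallback, from 16 back to 18: Appel bromination of 16 (CBr4, PPh3, 2,6-lutidine, CH2Cl2, 0 °C) gives the allylic bromide F5. This alkylates 17 (3 equiv) with KHCO3 in DMF at rt, where only the most acidic 4-OH is deprotonated, giving 18 by Williamson etherification.

**Further compounds**
F1 | step 12 | methyl (2E)-3-[2,6-dihydroxy-4-({(2E,6E)-8-[(4S,5S)-5-(2-hydroxypropan-2-yl)-2,2-dimethyl-1,3-dioxolan-4-yl]-3,7-dimethylocta-2,6-dien-1-yl}oxy)phenyl]prop-2-enoate | C/C(=C\COc1cc(O)c(/C=C/C(=O)OC)c(O)c1)CC/C=C(\C)C[C@H](O1)[C@H](OC1(C)C)C(C)(C)O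
F2 | step 9 | (3E)-5-{[tert-butyl(diphenyl)silyl]oxy}-3-methylpent-3-en-1-ol | CC(C)(C)[Si](c1ccccc1)(c1ccccc1)OC/C=C(\C)CCO
F3 | step 9 | tert-butyl{[(2E)-5-iodo-3-methylpent-2-en-1-yl]oxy}diphenylsilane | CC(C)(C)[Si](c1ccccc1)(c1ccccc1)OC/C=C(\C)CCI
F4 | step 9 | [(3E)-5-{[tert-butyl(diphenyl)silyl]oxy}-3-methylpent-3-en-1-yl]zinc iodide | CC(C)(C)[Si](c1ccccc1)(c1ccccc1)OC/C=C(\C)CC[Zn]I
F5 | step 11 | 2-[(4S,5S)-5-[(2E,6E)-8-bromo-2,6-dimethylocta-2,6-dien-1-yl]-2,2-dimethyl-1,3-dioxolan-4-yl]propan-2-ol | BrC/C=C(\C)CC/C=C(\C)C[C@H](O1)[C@H](OC1(C)C)C(C)(C)O
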